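**Plan**

- Numbering: ring A is the fused dimethoxybenzene and ring B the saturated ring (C1 aryl-bearing, C2, C3, C4); C9 and C9' are the methylene arms on C2 and C3, and C1' is the ipso carbon of the pendant aryl.
- Retrosynthesis: cut the two arm O–CH3 bonds, then C9–O (traced back to a C9–Si bond of a cis-fused oxasilinane), then C2–C9 and C1–C1' in one operation, then Si–O9'. The remaining dihydronaphthalene is cut at C1–C8a and C3–C4.
- Forward: a Stobbe condensation joins C4 to C3 and a Friedel–Crafts acylation closes ring B at C1–C8a. The C1 ketone is converted into the C1=C2 styrene, the key step closes the oxasilinane and attaches the aryl ring, and oxidation at silicon and O-methylation finish the synthesis.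
- Enabling feature: C2 carries a CH2O arm cis to the CH2O arm on C3, and C1 carries an aryl group trans to it and lies para (through C8a) to the C6 methoxy group of ring A. A C9 radical tethered through silicon to O9' can therefore add to C2 of a C1=C2 alkene in ring B, and the C1 cation that follows can be arylated.
- Stereochemistry: C3 comes from asymmetric hydrogenation, C2 from the tether (cis to C9'), and C1 from attack of veratrole anti to the new C2–C9 bond.

Key step: step 9

Assumption: (S)-BINAP is taken to be the ligand antipode that delivers the R acid 4 in step 2; should the sense of induction be the reverse, (R)-BINAP is used and nothing else changes.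

**Route**

Step 1
Reactants: 1 veratraldehyde (3,4-dimethoxybenzaldehyde); 2 dimethyl succinate
Product: 3 (E)-4-(3,4-dimethoxyphenyl)-3-(methoxycarbonyl)but-3-enoic acid
Conditions: NaOMe, MeOH, reflux; then aq. HCl
Reagents that add atoms: none
Why: Stobbe condensation: the succinate enolate adds to the aldehyde, the aldolate lactonises onto the far ester, and base-induced opening of the paraconate should give the E half-ester with the free acid on the CH2 arm and the aryl group trans to the ester.

Step 2
Reactants: 3 (E)-4-(3,4-dimethoxyphenyl)-3-(methoxycarbonyl)but-3-enoic acid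
Product: 4 (R)-4-(3,4-dimethoxyphenyl)-3-(methoxycarbonyl)butanoic acid
Conditions: H2 (20 atm), Ru(OAc)2[(S)-BINAP] (0.5 mol %), MeOH, 40 °C
Reagents that add atoms: none
Why: Carboxylate-directed asymmetric hydrogenation (Noyori-type ruthenium–BINAP reduction of an itaconate-type unsaturated acid): the free acid anchors the substrate on the metal and the ligand decides which alkene face takes up hydrogen, which sets the carbon that becomes C3 as R.

Step 3
Reactants: 4 (R)-4-(3,4-dimethoxyphenyl)-3-(methoxycarbonyl)butanoic acid
Product: 5 methyl (R)-6,7-dimethoxy-4-oxo-1,2,3,4-tetrahydronaphthalene-2-carboxylate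
Conditions: TFAA, TFA, 0 °C to rt
Reagents that add atoms: none
Why: Intramolecular Friedel–Crafts acylation through the mixed trifluoroacetic anhydride: the electron-rich ring is attacked para to its 3-methoxy group, closing ring B as the 6,7-dimethoxytetralone, and the stereocentre, which is not α to the new ketone and is not enolised in acid, is left alone.

Step 4
Reactants: 5 methyl (R)-6,7-dimethoxy-4-oxo-1,2,3,4-tetrahydronaphthalene-2-carboxylate
Product: 6 (3R)-3-(hydroxymethyl)-6,7-dimethoxy-1,2,3,4-tetrahydronaphthalen-1-ol (mixture of C1 epimers)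
Conditions: LiAlH4, THF, 0 °C to rt; Fieser work-up
Reagents that add atoms: none
Why: Hydride reduction of ketone and ester with LiAlH4 removes the only carbonyl group next to the stereocentre, and the configuration of the new carbinol is of no consequence because that carbon becomes sp2 in step 6.

Step 5
Reactants: 6 (3R)-3-(hydroxymethyl)-6,7-dimethoxy-1,2,3,4-tetrahydronaphthalen-1-ol
Product: 7 (3R)-3-{[(tert-butyldiphenylsilyl)oxy]methyl}-6,7-dimethoxy-1,2,3,4-tetrahydronaphthalen-1-ol (mixture of C1 epimers)
Conditions: TBDPSCl (1.05 equiv), imidazole, CH2Cl2, 0 °C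
Reagents that add atoms: tert-butyl(chloro)diphenylsilane, CC(C)(C)[Si](Cl)(c1ccccc1)c1ccccc1
Why: Selective silylation of the primary alcohol by a bulky chlorosilane; the C9' oxygen has to be masked because a free hydroxymethyl group 1,3 to the benzylic carbinol would trap the C1 cation as a bridged ether during dehydration.

Step 6
Reactants: 7 (3R)-3-{[(tert-butyldiphenylsilyl)oxy]methyl}-6,7-dimethoxy-1,2,3,4-tetrahydronaphthalen-1-ol
Product: 8 tert-butyl{[(2R)-6,7-dimethoxy-1,2-dihydronaphthalen-2-yl]methoxy}diphenylsilane
Conditions: Burgess reagent, toluene, rt to 50 °C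
Reagents that add atoms: none
Why: Burgess dehydration: the sulfamate ester of the benzylic alcohol undergoes syn elimination with a C2 hydrogen (the only β-hydrogens), which should give the C1=C2 styrene under non-acidic conditions that spare the silyl ether and do not touch C3.

Step 7
Reactants: 8 tert-butyl{[(2R)-6,7-dimethoxy-1,2-dihydronaphthalen-2-yl]methoxy}diphenylsilane
Product: 9 [(2R)-6,7-dimethoxy-1,2-dihydronaphthalen-2-yl]methanol
Conditions: TBAF, THF, 0 °C to rt
Reagents that add atoms: none
Why: Fluoride-induced desilylation frees the primary alcohol without affecting the styrene or the stereocentre.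

Step 8
Reactants: 9 [(2R)-6,7-dimethoxy-1,2-dihydronaphthalen-2-yl]methanol; 10 (bromomethyl)chlorodimethylsilane
Product: 12 {[(2R)-6,7-dimethoxy-1,2-dihydronaphthalen-2-yl]methoxy}(iodomethyl)dimethylsilane, via bromomethylsilyl ether 11 (not isolated)
Conditions: i-Pr2NEt, MeCN, 0 °C; then NaI (3 equiv), rt, dark; salts filtered off, product used at once
Reagents that add atoms: sodium iodide, [Na+].[I-]
Why: O-silylation of the primary alcohol with the chlorosilane (the classical tether of silicon-tethered radical cyclisations) is followed in the same flask by Finkelstein exchange, which is fast at an α-silyl carbon and is driven by precipitation of NaBr from acetonitrile.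

Step 9
Reactants: 12 {[(2R)-6,7-dimethoxy-1,2-dihydronaphthalen-2-yl]methoxy}(iodomethyl)dimethylsilane; 13 veratrole (1,2-dimethoxybenzene)
Product: 14 (1R,2S,3R)-1-(3,4-dimethoxyphenyl)-6,7-dimethoxytetralin whose C2 methylene (C9) and C3 methylene (C9') are joined as C9–SiMe2–O–C9' (2,3-cis-fused dimethyl-oxasilinane)
Conditions: fac-Ir(ppy)3 (1 mol %), veratrole (20 equiv), 2,6-di-tert-butylpyridine (1.5 equiv), CH2Cl2 (degassed), blue LEDs (450 nm), rt
Reagents that add atoms: none
Why: Proposed new method: the photoexcited trivalent iridium complex fac-Ir(ppy)3 transfers an electron to the C–I bond, the α-silyl radical at C9 adds to C2 of the styrene, and the C1 benzylic radical (para to the C6 methoxy group) is oxidised by the tetravalent iridium formed in the first event, or trapped by iodine and ionised, to the C1 cation, which veratrole captures para to one of its methoxy groups before the hindered pyridine takes up the proton. The closest known reactions are the tin-hydride Nishiyama–Stork cyclisation of halomethylsilyl ethers, the photoredox reduction of unactivated alkyl iodides, and the photoredox three-component alkyl-arylation of styrenes with electron-rich arenes; joining them in one redox-neutral cascade on a tethered substrate has not been shown. The oxasilinane closes 6-exo-trig (C9–Si–O–C9'–C3–C2), attack at C2 being preferred over C1 because it leaves a benzylic radical. C2 is set by the tether, since the four-atom chain anchored on the neighbouring C3 reaches the C2 lobe only on its own face and the ring fusion should therefore be cis; C1 is set by approach of the arene anti to the new C2–C9 bond, on the face away from both arms, which gives the 1,2-trans relationship. The step needs oxidation and arylation to outrun hydrogen abstraction and loss of the C2 proton, and it needs acid to be kept away from the styrene; the absence of hydrogen donors, the electron-rich ring A, the large excess of veratrole and a base too hindered to attack the cation are meant to secure this.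

Step 10
Reactants: 14 the cis-fused oxasilinane of step 9
Product: 15 [(1R,2S,3R)-1-(3,4-dimethoxyphenyl)-6,7-dimethoxy-1,2,3,4-tetrahydronaphthalene-2,3-diyl]dimethanol
Conditions: H2O2 (30 % aq.), KF, KHCO3, THF/MeOH, rt to 40 °C
Reagents that add atoms: hydrogen peroxide, OO
Why: Tamao–Fleming oxidation: fluoride and peroxide add to the alkoxysilane, C9 migrates from silicon to oxygen (a primary carbon, so no stereochemical issue) and hydrolysis of the Si–O bonds should release the cis diol, the arenes and the C1–H bond being inert to basic peroxide.

Step 11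
Reactants: 15 [(1R,2S,3R)-1-(3,4-dimethoxyphenyl)-6,7-dimethoxy-1,2,3,4-tetrahydronaphthalene-2,3-diyl]dimethanol
Product: 16 (1R,2S,3R)-1-(3,4-dimethoxyphenyl)-6,7-dimethoxy-2,3-bis(methoxymethyl)-1,2,3,4-tetrahydronaphthalene
Conditions: NaH, MeI, THF/DMF, 0 °C to rt
Reagents that add atoms: iodomethane, CI
Why: Double Williamson etherification of the two primary alkoxides with iodomethane; no stereocentre carries a hydrogen acidic enough for NaH, so the configuration is retained.

**Compound list**

1 | veratraldehyde (3,4-dimethoxybenzaldehyde) | COc1ccc(C=O)cc1OC | starting material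
2 | dimethyl succinate | COC(=O)CCC(=O)OC | starting material
3 | (E)-4-(3,4-dimethoxyphenyl)-3-(methoxycarbonyl)but-3-enoic acid | COC(=O)/C(CC(=O)O)=C/c1ccc(OC)c(OC)c1 | intermediate
4 | (R)-4-(3,4-dimethoxyphenyl)-3-(methoxycarbonyl)butanoic acid | COC(=O)[C@@H](CC(=O)O)Cc1ccc(OC)c(OC)c1 | intermediate
5 | methyl (R)-6,7-dimethoxy-4-oxo-1,2,3,4-tetrahydronaphthalene-2-carboxylate | COC(=O)[C@@H]1Cc2cc(OC)c(OC)cc2C(=O)C1 | intermediate
6 | (3R)-3-(hydroxymethyl)-6,7-dimethoxy-1,2,3,4-tetrahydronaphthalen-1-ol, C1 epimers | OC[C@@H]1Cc2cc(OC)c(OC)cc2C(O)C1 | intermediate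
7 | (3R)-3-{[(tert-butyldiphenylsilyl)oxy]methyl}-6,7-dimethoxy-1,2,3,4-tetrahydronaphthalen-1-ol, C1 epimers | CC(C)(C)[Si](OC[C@@H]1Cc2cc(OC)c(OC)cc2C(O)C1)(c1ccccc1)c1ccccc1 | intermediate
8 | tert-butyl{[(2R)-6,7-dimethoxy-1,2-dihydronaphthalen-2-yl]methoxy}diphenylsilane | CC(C)(C)[Si](OC[C@@H]1Cc2cc(OC)c(OC)cc2C=C1)(c1ccccc1)c1ccccc1 | intermediate
9 | [(2R)-6,7-dimethoxy-1,2-dihydronaphthalen-2-yl]methanol | OC[C@@H]1Cc2cc(OC)c(OC)cc2C=C1 | intermediate
10 | (bromomethyl)chlorodimethylsilane | C[Si](C)(Cl)CBr | starting material
11 | (bromomethyl){[(2R)-6,7-dimethoxy-1,2-dihydronaphthalen-2-yl]methoxy}dimethylsilane | BrC[Si](C)(C)OC[C@@H]1Cc2cc(OC)c(OC)cc2C=C1 | intermediate (not isolated)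
12 | {[(2R)-6,7-dimethoxy-1,2-dihydronaphthalen-2-yl]methoxy}(iodomethyl)dimethylsilane | IC[Si](C)(C)OC[C@@H]1Cc2cc(OC)c(OC)cc2C=C1 | intermediate
13 | veratrole (1,2-dimethoxybenzene) | COc1ccccc1OC | starting material
14 | (1R,2S,3R)-1-(3,4-dimethoxyphenyl)-6,7-dimethoxytetralin with C9–SiMe2–O–C9' bridge (2,3-cis-fused dimethyl-oxasilinane) | C[Si]1(C)OC[C@@H]2Cc3cc(OC)c(OC)cc3[C@@H](c3ccc(OC)c(OC)c3)[C@@H]2C1 | intermediate
15 | [(1R,2S,3R)-1-(3,4-dimethoxyphenyl)-6,7-dimethoxy-1,2,3,4-tetrahydronaphthalene-2,3-diyl]dimethanol | OC[C@@H]1Cc2cc(OC)c(OC)cc2[C@@H](c2ccc(OC)c(OC)c2)[C@@H]1CO | intermediate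
16 | (1R,2S,3R)-1-(3,4-dimethoxyphenyl)-6,7-dimethoxy-2,3-bis(methoxymethyl)-1,2,3,4-tetrahydronaphthalene | COC[C@@H]1Cc2cc(OC)c(OC)cc2[C@@H](c2ccc(OC)c(OC)c2)[C@@H]1COC | target

**Step count**

Total step count: 11. Longest linear sequence: 11 steps (1 to 16).

**Steps most likely to fail**

Step 9. Several processes could defeat the cascade:
- electron transfer to the C–I bond may be too slow;
- the silylmethyl radical may take the C3 hydrogen by 1,5-transfer instead of cyclising;
- the C1 cation may lose the C2 proton or be intercepted before arylation;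
- adventitious acid may add veratrole to the styrene without cyclisation.

The fallback sets out from 12 and comes back at 14 using known reactions. Tin-hydride radical cyclisation under air (Bu3SnH, dry air, toluene, rt) runs the same 6-exo closure and traps the C1 radical with oxygen, giving the benzylic hydroperoxide F1. PPh3 reduces this to the benzylic alcohol F2 (cis-fused oxasilinane, C1 epimers). Ionisation of F2 with trifluoroacetic acid in CH2Cl2 at low temperature in the presence of veratrole 13 (Friedel–Crafts alkylation through the same C1 cation, hence the same facial preference) should then give 14.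

Step 8. The tether may be lost by hydrolysis during halide exchange and isolation, or the exchange may stay incomplete on a silyl ether that cannot be chromatographed. The fallback sets out from 9 and comes back at 12, with the halide exchange done on a robust silane before the substrate is involved. (Chloromethyl)dimethyl(phenyl)silane and NaI in refluxing acetone give (iodomethyl)dimethyl(phenyl)silane F3. Triflic acid in CH2Cl2 cleaves the silicon–phenyl bond to give (iodomethyl)dimethylsilyl trifluoromethanesulfonate F4. F4 silylates 9 with 2,6-lutidine at −78 °C to give 12 in one mild operation.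

Step 6. Ionisation at C1 may be followed by capture of the cation by the silyloxy oxygen (bridged ether with loss of the silyl group), or by cationic oligomerisation of the electron-rich styrene. The fallback sets out from 7 and comes back at 8 without any cation at C1. Oxidation with Dess–Martin periodinane gives the tetralone silyl ether F5. KN(SiMe3)2 and PhNTf2 in THF at −78 °C give the enol triflate F6; the stereocentre is β to the ketone and not acidic. Reduction with Pd(OAc)2, PPh3, HCO2H and Et3N in DMF replaces the C–O bond by C–H and delivers 8.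

Further compounds
F1 | step 9 | cis-fused dimethyl-oxasilinane of 6,7-dimethoxytetralin bearing a hydroperoxy group at C1 (C1 epimers) | C[Si]1(C)OC[C@@H]2Cc3cc(OC)c(OC)cc3C(OO)[C@@H]2C1
F2 | step 9 | cis-fused dimethyl-oxasilinane of 6,7-dimethoxytetralin bearing a hydroxy group at C1 (C1 epimers) | C[Si]1(C)OC[C@@H]2Cc3cc(OC)c(OC)cc3C(O)[C@@H]2C1
F3 | step 8 | (iodomethyl)dimethyl(phenyl)silane | C[Si](C)(CI)c1ccccc1
F4 | step 8 | (iodomethyl)dimethylsilyl trifluoromethanesulfonate | C[Si](C)(CI)OS(=O)(=O)C(F)(F)F
F5 | step 6 | (3R)-3-{[(tert-butyldiphenylsilyl)oxy]methyl}-6,7-dimethoxy-3,4-dihydronaphthalen-1(2H)-one | CC(C)(C)[Si](OC[C@@H]1Cc2cc(OC)c(OC)cc2C(=O)C1)(c1ccccc1)c1ccccc1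
F6 | step 6 | (3R)-3-{[(tert-butyldiphenylsilyl)oxy]methyl}-6,7-dimethoxy-3,4-dihydronaphthalen-1-yl trifluoromethanesulfonate | CC(C)(C)[Si](OC[C@@H]1Cc2cc(OC)c(OC)cc2C(OS(=O)(=O)C(F)(F)F)=C1)(c1ccccc1)c1ccccc1
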